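Assumption: the SMILES contains no stereocentre, no stereogenic double bond and no axis hindered enough to be resolved. Target 14 is therefore achiral, "single enantiomer" sets no task, and no step has to control configuration.

## Structural features

The target 14 is an isoflavone. It is a 5,7-dihydroxy-4H-chromen-4-one (benzene ring A fused to pyranone ring C) joined through the C3–C1′ bond to a pentasubstituted benzene ring B. Ring B carries, in unbroken order, C1′ (ring C), C2′–OH, C3′–CH2CH2C(CH3)2OH, C4′–OMe and C5′–OMe; only C6′ bears hydrogen. There are no stereocentres, so nothing stereochemical stands next to anything else.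

There are three fragile points:
- The tertiary alcohol lies within reach of O2′. Strong acid closes it to a 2,2-dimethylchroman or dehydrates it to a prenyl group.
- The electrophilic C2 of ring C can be attacked by bases, amines and even O2′.
- Ring B is very electron-rich and easily oxidised.

The real difficulty is twofold. The C3–C1′ bond must be made to a crowded, electron-rich carbon. The three ring-B oxygens must also be told apart (O2′ free, O4′ and O5′ methylated) inside a contiguous five-substituent array.

The key step exploits the fact that O2′ and O5′ are para to each other, with the free one (O2′) ortho to C1′. Ring B is thus a hydroquinone monomethyl ether: the rearomatised form of a cyclohexa-2,5-dienone (C2′=O, dimethyl ketal at C5′) that has accepted a carbon nucleophile at C1′. Its counterpart is the C2=C3 unit of ring C, which is the β,α-carbon pair of an o-hydroxyaryl enaminone and is nucleophilic exactly at C3.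

## Logic of the disconnections

**14 ⇒ 13.** The two O–CH2Ph bonds at O5 and O7 are cut, a change of functional groups only. Free A-ring phenols would be alkylated by the amide acetal that makes 10, and they would turn ring A into a competing nucleophile in the key step. Benzyl leaves under neutral hydrogenolysis, which endangers neither the tertiary alcohol (acid) nor C2 (base). The demand is that hydrogenolysis stops before C2=C3 is saturated.

**13 ⇒ 7 + 10 (key disconnection).** C3–C1′ and O1–C2 are cut, and ring B goes back from an arene to a cross-conjugated dienone.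
- Reason: once the C5′ ketal of 7 is ionised, C1′ becomes the only open electrophilic carbon of ring B, and the α-carbon of 10 is the natural C3 nucleophile.
- Gain: the molecule falls into two halves, each reachable in four steps or fewer. Ring B needs no halogen, boron or protecting group. O2′ and O5′ are distinguished by oxidation state (ketone versus ketal), not by selective alkylation.
- Demand: attack at C1′ through carbon, ring closure by the A-ring oxygen, and an acid mild enough for the tertiary alcohol.
- One-sentence test: acid-triggered addition of the α-carbon of 10 to C1′ of the dearomatised ring B of 7, with rearomatisation and pyranone closure. This sentence fits neither a cross-coupling nor a deoxybenzoin route.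

**7 ⇒ 6.** The C2′=O group is taken back to a second dimethyl ketal. The symmetrical oxidation level of 6 comes directly from an arene. The two ketals differ electronically, because only C2′ is vinylogous to the 4′-methoxy group. The demand is hydrolysis of exactly one ketal, the one at C2′.

**6 ⇒ 5.** The two newly formed C–OMe bonds at C2′ and C5′ are cut, which reverses the dearomatisation. An anode does this without a chemical oxidant and without ever passing through a free phenol, so ring B needs no protecting group. The demand is that oxidation takes place on the ring and not on the benzylic CH2 or the alcohol.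

**5 ⇒ 4.** The C–OH bond of the tertiary carbinol is cut. The hydrated chain becomes a prenyl group, which can be introduced with a cheap allylic halide. The demand is Markovnikov hydration under non-acidic, non-electrophilic conditions that leave the arene alone.

**4 ⇒ 1 + 2.** The C3′–CH2 bond is cut. C3′ lies between two methoxy groups of 1 and is the kinetically most acidic ring position. The 1′–5′ substitution pattern therefore follows from one commercial arene. The demand is clean metalation at that site and SN2 (not SN2′) alkylation.

**10 ⇒ 9.** The C2=C3 double bond is cut, removing carbon C2 with its dimethylamino group. C2 comes from an amide acetal and C3 is the acetyl methyl carbon. The demand is that the chelated hydroxyl stays free.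

**9 ⇒ 8.** Two O–CH2Ph bonds are cut. The hydrogen bond of one ortho hydroxyl to the acetyl group gives the selectivity needed to leave exactly the future O1 unprotected.

## Other disconnections considered

**Alternative 1:** cut C3–C1′ alone as a cross-coupling; this is the first idea that comes to mind. The forward key step is a Suzuki–Miyaura coupling of 5,7-bis(benzyloxy)-3-iodochromen-4-one A1 with the 2-benzyloxy-arylboronic acid A2, followed by hydrogenolysis.
- The plan is sound, but the coupling forms one bond only, and ring C must be closed beforehand in a separate iodocyclisation.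
- Ring B would have to be made as the free phenol, halogenated at C1′, protected at O2′ and borylated. These operations only prepare the coupling and would add about five steps.
- A2 is an ortho-alkoxy, strongly electron-rich boronic acid, a class prone to protodeboronation in aqueous base. The same base threatens C2 of A1.
- The O2′/O5′ differentiation is not solved by the key step and has to be bought separately.

**Alternative 2:** cut C3–C1′ by moving ring B back to C2, a biomimetic 1,2-aryl shift in the manner of isoflavone synthase. In the forward direction, a Claisen–Schmidt condensation of 9 with the benzaldehyde A3 gives the chalcone A4. Thallium(III) or an aryl-λ3-iodane in methanol then triggers the oxidative aryl migration, and acid closes ring C.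
- The electron-rich ring B would migrate well.
- However, the oxidant meets a protected hydroxyquinol ring that is easier to oxidise than the enone, so ring oxidation is the expected competitor.
- A3 needs formylation and O2′ protection on top of the chemistry used here.
- Ring closure requires acid in the presence of the tertiary alcohol, and the sequence is longer by three to four steps.

**Alternative 3:** cut C1′–C2′, C2′–C3′ and C5′–C6′ and build ring B de novo. The forward key step is a Dötz benzannulation of the terminal alkyne A5 with the α-methoxyalkenyl Fischer carbene complex A6.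
- The terminal alkyne would place ring C next to the new phenol (C2′, from CO), and the carbene methoxy group would become 5′-OMe. Regiochemistry and O-differentiation are therefore inherent.
- The gain is paid for elsewhere. A5 needs iodocyclisation, Sonogashira coupling and desilylation. A6 needs a functionalised enol ether, its α-lithiation and stoichiometric chromium.
- α-Alkoxyalkenyl carbenes have more non-benzannulation pathways open to them.
- The count would be well above twelve steps, against eight here.

Key step: step 7

## Route

Step 1
Reactants: 1 1,2,4-trimethoxybenzene; 2 prenyl bromide (1-bromo-3-methylbut-2-ene)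
Product: 4 1,2,4-trimethoxy-3-(3-methylbut-2-en-1-yl)benzene, via aryllithium 3 (not isolated)
Conditions: n-BuLi, THF, 0 °C → rt; then 2, −78 °C → rt
Reagents that add atoms: none
Why: Directed ortho-metalation: C3 of 1 lies between two methoxy groups, so cooperative coordination directs n-BuLi to this proton. The aryllithium 3 then displaces the primary allylic bromide of 2 in an SN2 alkylation.

Step 2
Reactants: 4 1,2,4-trimethoxy-3-(3-methylbut-2-en-1-yl)benzene
Product: 5 2-methyl-4-(2,3,6-trimethoxyphenyl)butan-2-ol
Conditions: Mn(dpm)3 (cat.), PhSiH3, O2 (1 atm), i-PrOH, 0 °C → rt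
Reagents that add atoms: dioxygen, O=O
Why: Mukaiyama hydration (metal-hydride hydrogen-atom transfer): the hydrogen atom goes to the less substituted alkene carbon, the tertiary radical is trapped by O2 and the peroxide is reduced in situ, which gives the Markovnikov tertiary alcohol. The conditions are neutral and non-electrophilic, so the electron-rich arene is left alone.

Step 3
Reactants: 5 2-methyl-4-(2,3,6-trimethoxyphenyl)butan-2-ol
Product: 6 2-methyl-4-(2,3,3,6,6-pentamethoxycyclohexa-1,4-dien-1-yl)butan-2-ol
Conditions: Pt anode, Pt cathode, undivided cell, 1% KOH/MeOH, constant current, 0 °C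
Reagents that add atoms: methanol, CO
Why: Anodic two-electron bis-methoxylation of a 1,4-dimethoxyarene in basic methanol, a standard electrosynthesis of quinone bisketals: ring B is by far the most easily oxidised group of 5, and methanol adds at the two para carbons that already bear methoxy groups (C2′ and C5′) while hydrogen forms at the cathode. Capture of the C2′ cation by the side-chain hydroxyl instead of methanol would be harmless, because this ketal carbon is hydrolysed in step 4.

Step 4
Reactants: 6 2-methyl-4-(2,3,3,6,6-pentamethoxycyclohexa-1,4-dien-1-yl)butan-2-ol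
Product: 7 2-(3-hydroxy-3-methylbutyl)-3,4,4-trimethoxycyclohexa-2,5-dien-1-one
Conditions: AcOH/H2O/THF, 0 °C
Reagents that add atoms: water, O
Why: Regioselective monohydrolysis of a quinone bisketal: loss of methanol from C2′ gives a cation delocalised onto C4′ and stabilised there by the methoxy group, whereas ionisation at C5′ puts the charge only on C3′ and C1′, so the C2′ ketal goes first. The product is a vinylogous ester whose carbonyl group disfavours ionisation of the remaining ketal, so hydrolysis should stop at 7 in weak acid.

Step 5
Reactants: 8 2,4,6-trihydroxyacetophenone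
Product: 9 1-[2,4-bis(benzyloxy)-6-hydroxyphenyl]ethan-1-one
Conditions: BnBr (2.1 equiv), K2CO3, acetone, reflux
Reagents that add atoms: benzyl bromide, BrCc1ccccc1
Why: Williamson etherification: after the para and one ortho hydroxyl have reacted, the last hydroxyl is locked in a hydrogen bond to the acetyl oxygen and is the least nucleophilic. Alkylation should therefore stop at the bis-ether.

Step 6
Reactants: 9 1-[2,4-bis(benzyloxy)-6-hydroxyphenyl]ethan-1-one
Product: 10 (E)-1-[2,4-bis(benzyloxy)-6-hydroxyphenyl]-3-(dimethylamino)prop-2-en-1-one
Conditions: DMF-DMA, toluene, 95 °C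
Reagents that add atoms: N,N-dimethylformamide dimethyl acetal, COC(OC)N(C)C
Why: Condensation of a methyl ketone with an amide acetal (enaminone formation), standard for o-hydroxyacetophenones. The push–pull alkene adopts the E geometry and the chelated hydroxyl stays free.

Step 7
Reactants: 7 2-(3-hydroxy-3-methylbutyl)-3,4,4-trimethoxycyclohexa-2,5-dien-1-one; 10 (E)-1-[2,4-bis(benzyloxy)-6-hydroxyphenyl]-3-(dimethylamino)prop-2-en-1-one
Product: 13 5,7-bis(benzyloxy)-3-[2-hydroxy-3-(3-hydroxy-3-methylbutyl)-4,5-dimethoxyphenyl]-4H-chromen-4-one, via O-methylquinonium cation 11 (not isolated), via alpha-aryl enaminone 12 (not isolated)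
Conditions: C6F5CO2H (1.5 equiv), HFIP/CH2Cl2 (1:1), 4 Å MS, −20 °C, slow addition of 10; → rt
Reagents that add atoms: none
Why: Proposed new method: the carboxylic acid in strongly ionising, weakly nucleophilic HFIP removes one methoxy group from the C5′ ketal of 7 and gives cation 11, in which C5′=O+Me is by far the stronger of the two acceptors, so that its free β-carbon C1′ is the electrophilic site (C3′, the other β-carbon, is blocked by the side chain, and C6′ is β only to the weak vinylogous-ester carbonyl C2′=O). The α-carbon of the push–pull alkene of 10 (the future C3) adds to C1′, and loss of the protons at C1′ and C3 rearomatises ring B and restores the enaminone in 12, so that the former ketone oxygen appears as the free 2′-OH and the surviving ketal methoxy group as 5′-OMe without any selective O-alkylation. The chelated A-ring hydroxyl then adds to the aminomethine carbon (the future C2) and dimethylamine leaves as its salt, which closes ring C through O1–C2 by an addition–elimination that is 6-endo-trig on the enaminone C=C (6-exo-trig on its C-protonated iminium form). The closest known reaction types are the acid/HFIP-promoted coupling of quinone monoketals with arenes and alkenes at the carbon α to the carbonyl group, the Michael stage of the Nenitzescu reaction of enaminones with quinones, and the domino α-functionalisation/chromone annulation of o-hydroxyaryl enaminones with electrophiles; their combination on this pair of partners is new. No stereocentre is formed. Site selectivity is secured by the substrate as described, and direct Michael addition to un-ionised 7 at C6′ is disfavoured because C2′=O is deactivated by the 4′-methoxy group and C6′ is neopentyl-like next to the ketal. Closure through O2′ (five-membered ring) is the competing mode; it is 5-endo-trig on the push–pull alkene and starts from a hydroxyl crowded by the C3′ chain, whereas the A-ring hydroxyl is held in the plane of the enaminone by its hydrogen bond to the carbonyl oxygen. C–C bond formation has to outrun the proton-induced self-cyclisation of 10 with loss of dimethylamine, hence the slow addition of 10 to pre-ionised 7 at low temperature, and the tertiary alcohol should survive because the acid is only a carboxylic acid that is buffered by the liberated amine.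

Step 8
Reactants: 13 5,7-bis(benzyloxy)-3-[2-hydroxy-3-(3-hydroxy-3-methylbutyl)-4,5-dimethoxyphenyl]-4H-chromen-4-one
Product: 14 5,7-dihydroxy-3-[2-hydroxy-3-(3-hydroxy-3-methylbutyl)-4,5-dimethoxyphenyl]-4H-chromen-4-one (target)
Conditions: H2 (1 atm), 10% Pd/C, EtOAc/MeOH, rt, stopped after uptake of 2 equiv
Reagents that add atoms: none
Why: Catalytic hydrogenolysis of aryl benzyl ethers, the standard neutral end-game for polyhydroxyisoflavones. The non-benzylic tertiary alcohol, the methyl ethers and, with controlled uptake, the tetrasubstituted-like C2=C3 bond of the vinylogous ester are not affected.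

## Compound list

1 | 1,2,4-trimethoxybenzene | COc1ccc(OC)c(OC)c1 | starting material
2 | prenyl bromide (1-bromo-3-methylbut-2-ene) | CC(C)=CCBr | starting material
3 | (2,3,6-trimethoxyphenyl)lithium | [Li]c1c(OC)ccc(OC)c1OC | intermediate
4 | 1,2,4-trimethoxy-3-(3-methylbut-2-en-1-yl)benzene | COc1ccc(OC)c(CC=C(C)C)c1OC | intermediate
5 | 2-methyl-4-(2,3,6-trimethoxyphenyl)butan-2-ol | COc1ccc(OC)c(CCC(C)(C)O)c1OC | intermediate
6 | 2-methyl-4-(2,3,3,6,6-pentamethoxycyclohexa-1,4-dien-1-yl)butan-2-ol | COC1=C(CCC(C)(C)O)C(OC)(OC)C=CC1(OC)OC | intermediate
7 | 2-(3-hydroxy-3-methylbutyl)-3,4,4-trimethoxycyclohexa-2,5-dien-1-one | COC1=C(CCC(C)(C)O)C(=O)C=CC1(OC)OC | intermediate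
8 | 2,4,6-trihydroxyacetophenone | CC(=O)c1c(O)cc(O)cc1O | starting material
9 | 1-[2,4-bis(benzyloxy)-6-hydroxyphenyl]ethan-1-one | CC(=O)c1c(O)cc(OCc2ccccc2)cc1OCc1ccccc1 | intermediate
10 | (E)-1-[2,4-bis(benzyloxy)-6-hydroxyphenyl]-3-(dimethylamino)prop-2-en-1-one | CN(C)/C=C/C(=O)c1c(O)cc(OCc2ccccc2)cc1OCc1ccccc1 | intermediate
11 | O-methylquinonium cation: [3-(3-hydroxy-3-methylbutyl)-2-methoxy-4-oxocyclohexa-2,5-dien-1-ylidene](methyl)oxonium | COC1=C(CCC(C)(C)O)C(=O)C=CC1=[O+]C | intermediate
12 | (E)-1-[2,4-bis(benzyloxy)-6-hydroxyphenyl]-3-(dimethylamino)-2-[2-hydroxy-3-(3-hydroxy-3-methylbutyl)-4,5-dimethoxyphenyl]prop-2-en-1-one (labile push–pull alkene, drawn E) | CN(C)/C=C(\c1cc(OC)c(OC)c(CCC(C)(C)O)c1O)C(=O)c1c(O)cc(OCc2ccccc2)cc1OCc1ccccc1 | intermediate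
13 | 5,7-bis(benzyloxy)-3-[2-hydroxy-3-(3-hydroxy-3-methylbutyl)-4,5-dimethoxyphenyl]-4H-chromen-4-one | COc1cc(-c2coc3cc(OCc4ccccc4)cc(OCc4ccccc4)c3c2=O)c(O)c(CCC(C)(C)O)c1OC | intermediate
14 | 5,7-dihydroxy-3-[2-hydroxy-3-(3-hydroxy-3-methylbutyl)-4,5-dimethoxyphenyl]-4H-chromen-4-one (achiral) | COc1cc(-c2coc3cc(O)cc(O)c3c2=O)c(O)c(CCC(C)(C)O)c1OC | target

## Step count and least certain steps

Total step count: 8. Longest linear sequence: 6 (steps 1, 2, 3, 4, 7, 8). Steps 5 and 6 form the second branch.

**Step 7 (key step, proposed new method).** Three processes are the most likely to interfere: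
- Proton-induced self-cyclisation of 10 may occur before the C–C bond forms, because the acid that ionises 7 also activates the enaminone.
- After coupling, the ring may close through the 2′-oxygen instead of the A-ring oxygen, because both hydroxyls can reach the same aminomethine carbon.
- The tertiary alcohol may ionise under acid and be captured by the neighbouring 2′-OH.

The fallback uses known chemistry only. It sets out from 7 and 10 and comes back to the route at 14.
- Iodine in methanol converts 10 into 5,7-bis(benzyloxy)-3-iodo-4H-chromen-4-one F1 (iodocyclisation of the enaminone).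
- In parallel, 7 is reduced with zinc in acetic acid, with loss of methanol, to 2-(3-hydroxy-3-methylbutyl)-3,4-dimethoxyphenol F2.
- NBS brominates the position ortho to the hydroxyl and para to the 3-methoxy group and gives 6-bromo-2-(3-hydroxy-3-methylbutyl)-3,4-dimethoxyphenol F3.
- Benzyl bromide and K2CO3 give 4-[2-(benzyloxy)-3-bromo-5,6-dimethoxyphenyl]-2-methylbutan-2-ol F4.
- Miyaura borylation (B2pin2, Pd(dppf)Cl2, KOAc) gives the pinacol boronate F5.
- Suzuki–Miyaura coupling of F1 with F5 (Pd catalyst, K2CO3, dioxane/water) gives the tri-O-benzyl isoflavone F6. Its blocked O2′ cannot attack C2.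
- Hydrogenolysis as in step 8 gives 14.

**Step 3.** Oxidation may divert to the benzylic CH2 of the side chain (side-chain methoxylation), or the electrode may foul, because an alkyl-substituted trialkoxyarene radical cation can also lose a benzylic proton. The fallback sets out from 5 (with 10) and comes back at 13, so it also bypasses step 4.
- Ceric ammonium nitrate in aqueous acetonitrile demethylates 5 oxidatively to 2-(3-hydroxy-3-methylbutyl)-3-methoxy-1,4-benzoquinone F7.
- In F7 the carbonyl that is not vinylogous to the methoxy group directs the Michael addition of 10 (acetic acid, rt) to the same carbon, C1′. Chromone closure then gives the 2′,5′-dihydroxy isoflavone F8.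
- One equivalent of dimethyl sulfate with K2CO3 methylates the unhindered 5′-OH in preference to the 2′-OH. The 2′-OH is flanked on both sides and hydrogen-bonded to C4=O. This gives 13.

**Step 1.** Incomplete or misdirected metalation, SN2′ attack on the allylic bromide and halogen–metal exchange with homocoupling could all erode the alkylation, because a doubly ortho-substituted aryllithium is a hindered nucleophile. The fallback sets out from 1 and comes back at 5, so it also bypasses step 2.
- The same lithiation is quenched with DMF to give 2,3,6-trimethoxybenzaldehyde F9.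
- Claisen–Schmidt condensation with acetone (NaOH) gives (E)-4-(2,3,6-trimethoxyphenyl)but-3-en-2-one F10.
- Hydrogenation (H2, Pd/C) gives 4-(2,3,6-trimethoxyphenyl)butan-2-one F11.
- Methylmagnesium bromide gives 5.

**Step 8.** Saturation of C2=C3 may compete with cleavage of the slower, peri-hindered 5-O-benzyl group, because both occur on the same catalyst. The fallback removes hydrogen from the end-game altogether. It sets out from 8 (with 7) and comes back at 14.
- Allyl bromide and K2CO3 give 1-[2,4-bis(allyloxy)-6-hydroxyphenyl]ethan-1-one F12.
- DMF-DMA gives the enaminone F13.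
- Coupling with 7 under the conditions of step 7 gives the 5,7-di-O-allyl isoflavone F14.
- Pd(PPh3)4 with morpholine as allyl acceptor (Tsuji–Trost deallylation, THF, rt) gives 14.

## Further compounds

F1 | step 7 | 5,7-bis(benzyloxy)-3-iodo-4H-chromen-4-one | O=c1c(I)coc2cc(OCc3ccccc3)cc(OCc3ccccc3)c12
F2 | step 7 | 2-(3-hydroxy-3-methylbutyl)-3,4-dimethoxyphenol | COc1ccc(O)c(CCC(C)(C)O)c1OC
F3 | step 7 | 6-bromo-2-(3-hydroxy-3-methylbutyl)-3,4-dimethoxyphenol | COc1cc(Br)c(O)c(CCC(C)(C)O)c1OC
F4 | step 7 | 4-[2-(benzyloxy)-3-bromo-5,6-dimethoxyphenyl]-2-methylbutan-2-ol | COc1cc(Br)c(OCc2ccccc2)c(CCC(C)(C)O)c1OC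
F5 | step 7 | 4-[2-(benzyloxy)-5,6-dimethoxy-3-(4,4,5,5-tetramethyl-1,3,2-dioxaborolan-2-yl)phenyl]-2-methylbutan-2-ol | COc1cc(B2OC(C)(C)C(C)(C)O2)c(OCc2ccccc2)c(CCC(C)(C)O)c1OC
F6 | step 7 | 5,7-bis(benzyloxy)-3-[2-(benzyloxy)-3-(3-hydroxy-3-methylbutyl)-4,5-dimethoxyphenyl]-4H-chromen-4-one | COc1cc(-c2coc3cc(OCc4ccccc4)cc(OCc4ccccc4)c3c2=O)c(OCc2ccccc2)c(CCC(C)(C)O)c1OC
F7 | step 3 | 2-(3-hydroxy-3-methylbutyl)-3-methoxycyclohexa-2,5-diene-1,4-dione | COC1=C(CCC(C)(C)O)C(=O)C=CC1=O
F8 | step 3 | 5,7-bis(benzyloxy)-3-[2,5-dihydroxy-3-(3-hydroxy-3-methylbutyl)-4-methoxyphenyl]-4H-chromen-4-one | COc1c(O)cc(-c2coc3cc(OCc4ccccc4)cc(OCc4ccccc4)c3c2=O)c(O)c1CCC(C)(C)O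
F9 | step 1 | 2,3,6-trimethoxybenzaldehyde | COc1ccc(OC)c(C=O)c1OC
F10 | step 1 | (E)-4-(2,3,6-trimethoxyphenyl)but-3-en-2-one | COc1ccc(OC)c(/C=C/C(C)=O)c1OC
F11 | step 1 | 4-(2,3,6-trimethoxyphenyl)butan-2-one | COc1ccc(OC)c(CCC(C)=O)c1OC
F12 | step 8 | 1-[2,4-bis(allyloxy)-6-hydroxyphenyl]ethan-1-one | CC(=O)c1c(O)cc(OCC=C)cc1OCC=C
F13 | step 8 | (E)-1-[2,4-bis(allyloxy)-6-hydroxyphenyl]-3-(dimethylamino)prop-2-en-1-one | CN(C)/C=C/C(=O)c1c(O)cc(OCC=C)cc1OCC=C
F14 | step 8 | 5,7-bis(allyloxy)-3-[2-hydroxy-3-(3-hydroxy-3-methylbutyl)-4,5-dimethoxyphenyl]-4H-chromen-4-one | COc1cc(-c2coc3cc(OCC=C)cc(OCC=C)c3c2=O)c(O)c(CCC(C)(C)O)c1OC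
A1 | alternative 1 | 5,7-bis(benzyloxy)-3-iodo-4H-chromen-4-one | O=c1c(I)coc2cc(OCc3ccccc3)cc(OCc3ccccc3)c12
A2 | alternative 1 | [2-(benzyloxy)-3-(3-hydroxy-3-methylbutyl)-4,5-dimethoxyphenyl]boronic acid | COc1cc(B(O)O)c(OCc2ccccc2)c(CCC(C)(C)O)c1OC
A3 | alternative 2 | 2-(benzyloxy)-3-(3-hydroxy-3-methylbutyl)-4,5-dimethoxybenzaldehyde | COc1cc(C=O)c(OCc2ccccc2)c(CCC(C)(C)O)c1OC
A4 | alternative 2 | (E)-3-[2-(benzyloxy)-3-(3-hydroxy-3-methylbutyl)-4,5-dimethoxyphenyl]-1-[2,4-bis(benzyloxy)-6-hydroxyphenyl]prop-2-en-1-one | COc1cc(/C=C/C(=O)c2c(O)cc(OCc3ccccc3)cc2OCc2ccccc2)c(OCc2ccccc2)c(CCC(C)(C)O)c1OC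
A5 | alternative 3 | 5,7-bis(benzyloxy)-3-ethynyl-4H-chromen-4-one | C#Cc1coc2cc(OCc3ccccc3)cc(OCc3ccccc3)c2c1=O
A6 | alternative 3 | pentacarbonyl[(Z)-1,2-dimethoxy-6-methyl-6-(triethylsilyloxy)hept-2-en-1-ylidene]chromium(0), carbonyl ligands written as separate components | COC(/C(OC)=C/CCC(C)(C)O[Si](CC)(CC)CC)=[Cr].[C-]#[O+].[C-]#[O+].[C-]#[O+].[C-]#[O+].[C-]#[O+]
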